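The runs are calculated from invented constants; the scatter is artificial.

**A small charge.** Take a small charge of free catalyst, 2.5 mol% on the starting material, with one equivalent of second substrate, and ask what stands at 15 d.

all flasks: starting material 0.22 M
- south-east: second substrate 1 equiv; free catalyst 2.5 mol%; the very flask that is asked about, followed so far
- east: second substrate 1 equiv; free catalyst 3.8 mol%; run made earlier
- flask: second substrate 1.00 equiv; free catalyst 2.5 mol%; time 15 d

| run | time / d | target / % | uncatalysed product / % |
|---|---|---|---|
| south-east | 0.333 | 85.0 | 3.3 |
| south-east | 0.500 | 92.8 | 3.5 |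
| south-east | 0.833 | 95.9 | 4.3 |
| south-east | 1.25 | 94.4 | 4.4 |
| south-east | 2.08 | 96.3 | 4.1 |
| south-east | 3.00 | 95.0 | 4.1 |
| south-east | 5.00 | 95.2 | 3.7 |
| east | 0.833 | 97.4 | 3.0 |
| east | 1.67 | 96.9 | 3.7 |
| east | 2.50 | 97.4 | 3.3 |
| east | 3.00 | 95.4 | 2.8 |
| east | 4.00 | 96.2 | 2.3 |
| east | 5.00 | 96.0 | 2.6 |
| east | 6.00 | 96.8 | 1.7 |

(standard deviation of a reading: 1 percentage point)

- the earlier runs were read with a standard deviation of 1 percentage point

- how much target there is at 15 d, in percent of the starting material charged
- how much uncatalysed product there is at 15 d, in percent of the starting material charged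

**Fast rung.** Read the south-east flask at 0.333 d: target and uncatalysed product leave 11.7 % of the starting material unaccounted for. Treat that as one first-order decay, which gives, as a reading of the south-east run, a time constant of 0.155 d.

**Leak rung.** From 0.833 d on, the south-east readings look flat within their scatter. Sum them and divide uncatalysed product by target: these leak odds, the inverse of a selectivity factor, come to 0.0432. The east run, summed the same way over all its readings, reads 0.0287. The ratio of the odds reads 1.51 against 1.52 for the loadings, so take the odds as inverse to the loading at this strength of starting material. The leak's own time constant in the south-east run is then reckoned at 3.75 d, slower than the fast rung.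

**Long rung.** The asked time is 96.8 fast time constants, so both products stop growing well before it. For the asked flask, commit to 95.9 % target and 4.14 % uncatalysed product.

**The forecast.** It gives 96.8 % target (94.5 % to 99 %) and 1.5 % uncatalysed product (0.5 % to 3.2 %): “Extrapolating to 15 d leaves about 1–2% uncatalysed product.” Its uncatalysed figure is lower than the reckoning above.

**The result.** The flask gives 95.8 % target and 4.22 % uncatalysed product. Both forecast values count as right within the tolerance, though the uncatalysed product stands above the forecast's own high end. Left ten times as long, it holds 4.22 % uncatalysed product. Leak odds times the target give 4.14 %.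

    catalyst intermediate A → free catalyst + target (k = 51.0 h⁻¹)
    catalyst intermediate B → free catalyst + second product (k = 1.00 h⁻¹)
    starting material + free catalyst ⇌ catalyst intermediate A (K = 4.50 L mol⁻¹, k = 120 L mol⁻¹ h⁻¹)
    second substrate → decomposition product (k = 1.90 × 10⁻⁵ h⁻¹)
    second substrate + free catalyst ⇌ catalyst intermediate B (K = 6.00 L mol⁻¹, k = 6.10 L mol⁻¹ h⁻¹)
    starting material → uncatalysed product (k = 0.0110 h⁻¹)

**Second flask.** Charge starting material at a quarter of the strength, loadings held, so catalyst per volume falls equally. Carry the rule beyond the strength it was read at, scaling by catalyst per volume: the odds become 0.173, which reckons to 14.7 % uncatalysed product. The computed neighbour flask gives 10.8 %, with 89.2 % target.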